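**Retrosynthetic overview**
1. Ajugaciliatin A ⇐ 1,12-diol 25 (double Steglich esterification) ⇐ lactol 23 + 4-bromobutenolide 24 (C12–C13 bond by Nozaki–Hiyama–Kishi coupling).
2. 23 ⇐ Δ1(10)-ene 19: β-face hydroboration sets C10 and C1, glycol cleavage of the dihydroxylated allyl group gives C12; the chlorohydrin comes from the C4 methylidene.
3. C5 quaternary centre and C6 carbonyl ⇐ stereospecific 1,2-formyl shift of β-epoxy aldehyde 15 (key step) ⇐ trienol 13 (Sharpless epoxidation, oxidation).
4. 13 ⇐ bicyclic dienone 11 (dienyl triflate, Stille) ⇐ ring A closed by Heck reaction of iodo alcohol 9, then Dauben transposition.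
5. Ring B ⇐ 2-methylcyclohexenone by asymmetric conjugate methylation/allylation (C8, C9). Ring order: B, then A; the butenolide is attached last.

Assumption: atoms are numbered as in the target (ring A = C1–C5 and C10, ring B = C5–C10, C11/C12 on C9, C17 on C8, C18 on C4, C19 on C5, C20 on C9; α = face of C19 and C20, β = face of H-10), and the five numbered starting materials are taken as commercial.

**Step 1**
Reactants: 1 2-methylcyclohex-2-en-1-one; 2 allyl acetate
Product: 4 (2S,3R)-2-allyl-2,3-dimethylcyclohexan-1-one, via aluminium enolate 3 (not isolated)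
Conditions: Me3Al, copper thiophene-2-carboxylate (C5H3CuO2S, 2 mol %), chiral phosphoramidite ligand (4 mol %, enantiomer giving 3R), Et2O, −30 °C; then 2, Pd(PPh3)4 (5 mol %), THF, 0 °C to rt
Reagents that add atoms: trimethylaluminium, C[Al](C)C
Why: Copper-catalysed asymmetric conjugate addition sets C8 (3R) under ligand control, and Tsuji–Trost allylation of the regiodefined aluminium enolate 3 occurs anti to the new C8 methyl group, which sets the C9 quaternary centre (2S, allyl trans to the C8 methyl).

**Step 2**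
Reactants: 4 (2S,3R)-2-allyl-2,3-dimethylcyclohexan-1-one
Product: 5 (5R,6S)-6-allyl-5,6-dimethylcyclohex-2-en-1-one
Conditions: IBX, 4-methoxypyridine N-oxide, DMSO, 25 °C
Reagents that add atoms: none
Why: IBX dehydrogenation at the only enolisable α-position (C5) gives the enone and leaves both stereocentres untouched.

**Step 3**
Reactants: 5 (5R,6S)-6-allyl-5,6-dimethylcyclohex-2-en-1-one
Product: 6 (5R,6S)-6-allyl-2-iodo-5,6-dimethylcyclohex-2-en-1-one
Conditions: I2, pyridine, CH2Cl2, 0 °C to rt
Reagents that add atoms: iodine, II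
Why: Johnson α-iodination of an enone (pyridine adds to the unsubstituted β-carbon, the enolate is iodinated, pyridine is lost) places the halide on C5 for the later ring closure.

**Step 4**
Reactants: 6 (5R,6S)-6-allyl-2-iodo-5,6-dimethylcyclohex-2-en-1-one; 7 5-bromopent-1-ene
Product: 9 (5R,6S)-6-allyl-2-iodo-5,6-dimethyl-1-(pent-4-en-1-yl)cyclohex-2-en-1-ol (both C1 epimers), via pent-4-en-1-ylmagnesium bromide 8 (not isolated)
Conditions: 7, Mg, THF, rt; then 6, LaCl3·2LiCl, THF, −78 to 0 °C
Reagents that add atoms: none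
Why: Lanthanum-promoted 1,2-addition of the Grignard reagent to the hindered ketone outruns enolisation and iodine–magnesium exchange, and the new carbinol centre is erased in step 6 so its configuration does not matter.

**Step 5**
Reactants: 9 iodo alcohol
Product: 10 (3R,4S)-4-allyl-3,4-dimethyl-8-methylidene-3,4,5,6,7,8-hexahydronaphthalen-4a(2H)-ol (both C4a epimers)
Conditions: Pd(OAc)2 (10 mol %), PPh3, Ag2CO3, MeCN, 70 °C
Reagents that add atoms: none
Why: Intramolecular 6-exo-trig Heck reaction closes ring A and β-hydride elimination leaves the exocyclic C4 methylidene, while cyclisation onto the C9 allyl group would give an anti-Bredt bridgehead alkene and the silver salt prevents double-bond migration.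

**Step 6**
Reactants: 10 dienol
Product: 11 (3R,4S)-4-allyl-3,4-dimethyl-8-methylidene-3,4,5,6,7,8-hexahydronaphthalen-1(2H)-one
Conditions: pyridinium chlorochromate (C5H6NCrO3Cl), Celite, CH2Cl2, rt
Reagents that add atoms: none
Why: Dauben oxidative 1,3-transposition of the tertiary allylic alcohol through its chromate ester moves oxygen to C6 and the double bond to C5=C10.

**Step 7**
Reactants: 11 bicyclic dienone
Product: 12 (3R,4S)-4-allyl-3,4-dimethyl-8-methylidene-2,3,4,6,7,8-hexahydronaphthalen-1-yl trifluoromethanesulfonate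
Conditions: Tf2O, 2,6-di-tert-butyl-4-methylpyridine, CH2Cl2, 0 °C
Reagents that add atoms: trifluoromethanesulfonic anhydride, O=S(=O)(OS(=O)(=O)C(F)(F)F)C(F)(F)F
Why: O-triflation of the enone with loss of the γ-proton at C1 gives the thermodynamically preferred heteroannular dienyl triflate, the behaviour known for steroidal enones.

**Step 8**
Reactants: 12 trienyl triflate
Product: 13 [(3R,4S)-4-allyl-3,4-dimethyl-8-methylidene-2,3,4,6,7,8-hexahydronaphthalen-1-yl]methanol
Conditions: Bu3SnCH2OH, Pd(PPh3)4 (5 mol %), LiCl, 1,4-dioxane, 90 °C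
Reagents that add atoms: (tributylstannyl)methanol, CCCC[Sn](CO)(CCCC)CCCC
Why: Stille coupling of the alkenyl triflate with the hydroxymethyl stannane puts C19 on C6 and creates the allylic alcohol needed for the epoxidation.

**Step 9**
Reactants: 13 trienol
Product: 14 5β,6β-epoxy alcohol (oxirane on C5–C6 cis to the allyl group, CH2OH on C6)
Conditions: Ti(OiPr)4, L-(+)-diethyl tartrate, t-BuOOH, 4 Å molecular sieves, CH2Cl2, −25 °C
Reagents that add atoms: tert-butyl hydroperoxide, CC(C)(C)OO
Why: Sharpless asymmetric epoxidation touches only the allylic alcohol double bond, and L-(+)-tartrate (the sense that gives 2S,3S-epoxy alcohols from E-allylic alcohols) delivers oxygen to the β face, which is also the face away from the axial C9 methyl group (matched case).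

**Step 10**
Reactants: 14 5β,6β-epoxy alcohol
Product: 16 9β-allyl-5α-formyl-8α,9α-dimethyl-4(18)-methylidenedecal-1(10)-en-6-one, via epoxy aldehyde 15 (not isolated)
Conditions: Dess–Martin periodinane, NaHCO3, CH2Cl2, 0 °C; then BF3·OEt2, −78 °C
Reagents that add atoms: none
Why: Proposed new method: a tandem oxidation/1,2-formyl shift on a ring-fused, doubly vinylic tetrasubstituted epoxide, in which BF3 opens the C5–O bond of 15 to a cation stabilised by both flanking alkenes (C4=C18 and C10=C1) and the formyl group, the best migrating group on C6, shifts to C5 on the α face anti to the departing oxygen (inversion at C5), so the β-epoxide of step 9 becomes the α-formyl (C19) quaternary centre while C6 becomes the ketone and both alkenes survive; the closest known reaction type is the Lewis-acid rearrangement of α,β-epoxy ketones and aldehydes by 1,2-acyl shift (Meinwald-type, as in isophorone oxide to a 2-formyl ketone), which has not been shown for formyl migration to a divinyl carbinyl cation in a fused bicycle.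

**Step 11**
Reactants: 16 keto aldehyde
Product: 18 6α,19-diacetoxy-9β-allyl-8α,9α-dimethyl-4(18)-methylidenedecal-1(10)-ene, via diol 17 (not isolated)
Conditions: LiBH(s-Bu)3, THF, −78 °C; then Ac2O, DMAP, −78 °C to rt
Reagents that add atoms: acetic anhydride, CC(=O)OC(C)=O
Why: The bulky borohydride reduces the aldehyde and attacks the C6 ketone from the β face (axial attack, anti to the axial C5 substituent, with no internal hydride delivery) to give the equatorial 6α-alkoxide, and both alkoxides are acetylated in the same flask.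

**Step 12**
Reactants: 18 diacetate
Product: 19 6α,19-diacetoxy-18-chloro-4α-hydroxy-9β-allyl-8α,9α-dimethyldecal-1(10)-ene
Conditions: trichloroisocyanuric acid (0.35 equiv), acetone/H2O, 0 °C
Reagents that add atoms: trichloroisocyanuric acid, O=C1N(Cl)C(=O)N(Cl)C(=O)N1Cl; water, O
Why: Electrophilic chlorohydroxylation goes Markovnikov at the most accessible 1,1-disubstituted alkene (chlorine to C18), and the tertiary C4 cation is captured on the α face with anchimeric help of the 19-acetate (six-membered acetoxonium then hydrolysis) to give the 4α-hydroxy 18-chloride, while the Δ1(10) bond is buried between two quaternary carbons and the allyl group is the least nucleophilic alkene.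

**Step 13**
Reactants: 19 chlorohydrin
Product: 20 chlorohydrin with the C9 allyl group turned into 2,3-dihydroxypropyl (both carbinol epimers)
Conditions: K2OsO4·2H2O (2 mol %), N-methylmorpholine N-oxide, acetone/H2O, 0 °C
Reagents that add atoms: N-methylmorpholine N-oxide, C[N+]1([O-])CCOCC1; water, O
Why: Upjohn dihydroxylation picks the unhindered monosubstituted alkene over the buried trisubstituted Δ1(10) bond, and the new carbinol centre is removed in step 14.

**Step 14**
Reactants: 20 side-chain diol
Product: 23 1β,12-lactol (C12 hemiacetal closed on 1β-O; 6α,19-diacetoxy-18-chloro-4α-hydroxy; both anomers), via alkylborane 21 (not isolated), via tetraol 22 (not isolated)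
Conditions: BH3·SMe2, THF, 0 °C to rt; then NaBO3·4H2O, H2O, rt; then NaIO4, rt
Reagents that add atoms: sodium perborate, [Na+].[O-]OB=O
Why: Borane adds syn across the Δ1(10) bond from the β face, opposite to the axial C19 and C20 groups, which sets H-10β (trans ring fusion) and, after oxidation with retention, the equatorial 1β-OH, and Malaprade cleavage of the side-chain glycol gives the C12 aldehyde that closes onto 1β-OH as a six-membered lactol.

**Step 15**
Reactants: 23 lactol; 24 4-bromofuran-2(5H)-one
Product: 25 (12S)-1β,12-diol (ajugaciliatin A lacking both 2-methylbutanoyl groups)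
Conditions: CrCl2, NiCl2 (2 mol %), chiral oxazoline sulfonamide ligand (enantiomer giving 12S), Et3N, THF/MeCN, rt
Reagents that add atoms: none
Why: Nozaki–Hiyama–Kishi coupling in which the lactol reacts through its hydroxy aldehyde form with the alkenylchromium species made from the bromobutenolide (nickel-catalysed), and the chiral sulfonamide ligand on chromium sets 12S.

**Step 16**
Reactants: 25 (12S)-1β,12-diol; 26 (S)-2-methylbutanoic acid
Product: 27 ajugaciliatin A
Conditions: 26 (3 equiv), N,N'-diisopropylcarbodiimide, DMAP (0.2 equiv), CH2Cl2, 0 °C to rt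
Reagents that add atoms: none
Why: Steglich esterification acylates the two secondary hydroxyls while the tertiary 4-OH stays free, and the mild carbodiimide conditions keep the α-stereocentre of the acid.

**Compound list**
1 | 2-methylcyclohex-2-en-1-one | CC1=CCCCC1=O | starting material
2 | allyl acetate | CC(=O)OCC=C | starting material
3 | dimethylaluminium (3R)-2,3-dimethylcyclohex-1-en-1-olate | C[Al](C)OC1=C(C)[C@H](C)CCC1 | intermediate
4 | (2S,3R)-2-allyl-2,3-dimethylcyclohexan-1-one | C=CC[C@@]1(C)[C@H](C)CCCC1=O | intermediate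
5 | (5R,6S)-6-allyl-5,6-dimethylcyclohex-2-en-1-one | C=CC[C@@]1(C)[C@H](C)CC=CC1=O | intermediate
6 | (5R,6S)-6-allyl-2-iodo-5,6-dimethylcyclohex-2-en-1-one | C=CC[C@@]1(C)[C@H](C)CC=C(I)C1=O | intermediate
7 | 5-bromopent-1-ene | C=CCCCBr | starting material
8 | pent-4-en-1-ylmagnesium bromide | C=CCCC[Mg]Br | intermediate
9 | (5R,6S)-6-allyl-2-iodo-5,6-dimethyl-1-(pent-4-en-1-yl)cyclohex-2-en-1-ol (both C1 epimers) | C=CC[C@@]1(C)[C@H](C)CC=C(I)C1(O)CCCC=C | intermediate
10 | (3R,4S)-4-allyl-3,4-dimethyl-8-methylidene-3,4,5,6,7,8-hexahydronaphthalen-4a(2H)-ol (both C4a epimers) | C=CC[C@@]1(C)[C@H](C)CC=C2C1(O)CCCC2=C | intermediate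
11 | (3R,4S)-4-allyl-3,4-dimethyl-8-methylidene-3,4,5,6,7,8-hexahydronaphthalen-1(2H)-one | C=CC[C@@]1(C)[C@H](C)CC(=O)C2=C1CCCC2=C | intermediate
12 | (3R,4S)-4-allyl-3,4-dimethyl-8-methylidene-2,3,4,6,7,8-hexahydronaphthalen-1-yl trifluoromethanesulfonate | C=CC[C@@]1(C)[C@H](C)CC(OS(=O)(=O)C(F)(F)F)=C2C1=CCCC2=C | intermediate
13 | [(3R,4S)-4-allyl-3,4-dimethyl-8-methylidene-2,3,4,6,7,8-hexahydronaphthalen-1-yl]methanol | C=CC[C@@]1(C)[C@H](C)CC(CO)=C2C1=CCCC2=C | intermediate
14 | 5β,6β-epoxide of 13 (epoxy alcohol, oxirane cis to the allyl group, CH2OH on C6) | C=CC[C@@]1(C)[C@H](C)C[C@]3(CO)[C@@]2(O3)C1=CCCC2=C | intermediate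
15 | 5β,6β-epoxy aldehyde (14 with CH2OH oxidised to CHO) | C=CC[C@@]1(C)[C@H](C)C[C@]3(C=O)[C@@]2(O3)C1=CCCC2=C | intermediate
16 | 9β-allyl-5α-formyl-8α,9α-dimethyl-4(18)-methylidenedecal-1(10)-en-6-one | C=CC[C@@]1(C)[C@H](C)CC(=O)[C@]2(C=O)C1=CCCC2=C | intermediate
17 | 9β-allyl-5α-(hydroxymethyl)-8α,9α-dimethyl-4(18)-methylidenedecal-1(10)-en-6α-ol | C=CC[C@@]1(C)[C@H](C)C[C@H](O)[C@]2(CO)C1=CCCC2=C | intermediate
18 | 6α,19-diacetate of 17 | C=CC[C@@]1(C)[C@H](C)C[C@H](OC(C)=O)[C@]2(COC(C)=O)C1=CCCC2=C | intermediate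
19 | 6α,19-diacetoxy-18-chloro-4α-hydroxy-9β-allyl-8α,9α-dimethyldecal-1(10)-ene | C=CC[C@@]1(C)[C@H](C)C[C@H](OC(C)=O)[C@]2(COC(C)=O)C1=CCC[C@]2(O)CCl | intermediate
20 | 19 with the allyl group dihydroxylated (2,3-dihydroxypropyl on C9, both carbinol epimers) | OCC(O)C[C@@]1(C)[C@H](C)C[C@H](OC(C)=O)[C@]2(COC(C)=O)C1=CCC[C@]2(O)CCl | intermediate
21 | 1β-boryl, 10β-H adduct of 20 (hydroxyls shown free) | OCC(O)C[C@@]1(C)[C@H](C)C[C@H](OC(C)=O)[C@]2(COC(C)=O)[C@@H]1[C@H](B)CC[C@]2(O)CCl | intermediate
22 | tetraol: 20 with 1β-OH and 10β-H (trans-decalin) | OCC(O)C[C@@]1(C)[C@H](C)C[C@H](OC(C)=O)[C@]2(COC(C)=O)[C@@H]1[C@H](O)CC[C@]2(O)CCl | intermediate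
23 | 1β,12-lactol (C12 hemiacetal on 1β-O, both anomers; 6α,19-diacetoxy, 18-chloro, 4α-hydroxy) | OC3C[C@@]1(C)[C@H](C)C[C@H](OC(C)=O)[C@]2(COC(C)=O)[C@@H]1[C@H](O3)CC[C@]2(O)CCl | intermediate
24 | 4-bromofuran-2(5H)-one | O=C1OCC(Br)=C1 | starting material
25 | (12S)-1β,12-diol (ajugaciliatin A without the two 2-methylbutanoyl groups) | O[C@@H](C[C@@]1(C)[C@H](C)C[C@H](OC(C)=O)[C@]2(COC(C)=O)[C@@H]1[C@H](O)CC[C@]2(O)CCl)C1=CC(=O)OC1 | intermediate
26 | (S)-2-methylbutanoic acid | CC[C@H](C)C(=O)O | starting material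
27 | ajugaciliatin A | CC[C@H](C)C(=O)O[C@@H](C[C@@]1(C)[C@H](C)C[C@H](OC(C)=O)[C@]2(COC(C)=O)[C@@H]1[C@H](OC(=O)[C@@H](C)CC)CC[C@]2(O)CCl)C1=CC(=O)OC1 | target

**Step count and risks**
Total step count: 16. Longest linear sequence: 16 steps (1 to 27); 2, 7, 24 and 26 are used as bought.

Risk 1, step 10 (the proposed new formyl shift). The cation could instead give ring contraction by migration of C7, be trapped by the allyl group, or 15 could decompose. The fallback uses the known rearrangement of epoxy silyl ethers; it sets out from 14 and comes back at 17. Compound 14 is silylated (TBSOTf, 2,6-lutidine, CH2Cl2, −78 °C) to the epoxy silyl ether F1. Methylaluminium bis(4-bromo-2,6-di-tert-butylphenoxide) (CH2Cl2, −78 °C) then brings about the anti 1,2-shift of the siloxymethyl group to give the β-siloxy ketone F2. LiBH(s-Bu)3 reduces it to the 6α-alcohol F3, and Bu4NF removes the silyl group to give diol 17, which is acetylated (Ac2O, DMAP) to 18 as in the second half of step 11.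

Risk 2, step 12 (chlorohydrin). The reagent may also attack the Δ1(10) bond, give allylic chloride, or capture C4 from the wrong face. The fallback replaces electrophilic chlorohydroxylation by hydroxyl-directed epoxidation and chloride opening; it sets out from 16 and comes back at 19. Compound 16 is reduced with LiBH(s-Bu)3 and worked up with water to isolate diol 17. VO(acac)2/t-BuOOH (CH2Cl2, 0 °C) delivers oxygen from the 19-OH to the α face of the C4 methylidene and gives the 4α,18-epoxy diol F4. LiCl/AcOH in THF opens it at the primary C18 to the chlorohydrin triol F5, and Ac2O/pyridine/DMAP acetylates the primary and secondary hydroxyls to give 19.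

Risk 3, step 15 (coupling on the lactol with control of C12). The stable six-membered lactol may open too slowly, and ligand control at C12 may be weak. The fallback avoids the lactol by esterifying 1-OH before the aldehyde is set free; it sets out from 20 and comes back at 27. Compound 20 is protected as the acetonide F6 (2,2-dimethoxypropane, pyridinium tosylate). Hydroboration and perborate oxidation as in step 14 (no periodate) give the 1β-alcohol F7, which is esterified with 26 (N,N'-diisopropylcarbodiimide, DMAP) to the 1-ester F8. H5IO6 (EtOAc/H2O) cleaves the acetonide and the glycol to the free aldehyde F9. Nozaki–Hiyama–Kishi coupling with 24 (CrCl2, NiCl2, chiral sulfonamide ligand) gives the 12S-alcohol F10, and a second Steglich esterification with 26 gives 27.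

**Further compounds**
F1 | step 10 | tert-butyldimethylsilyl ether of epoxy alcohol 14 | C=CC[C@@]1(C)[C@H](C)C[C@]3(CO[Si](C)(C)C(C)(C)C)[C@@]2(O3)C1=CCCC2=C
F2 | step 10 | 9β-allyl-5α-(tert-butyldimethylsilyloxymethyl)-8α,9α-dimethyl-4(18)-methylidenedecal-1(10)-en-6-one | C=CC[C@@]1(C)[C@H](C)CC(=O)[C@]2(CO[Si](C)(C)C(C)(C)C)C1=CCCC2=C
F3 | step 10 | 6α-alcohol of F2 | C=CC[C@@]1(C)[C@H](C)C[C@H](O)[C@]2(CO[Si](C)(C)C(C)(C)C)C1=CCCC2=C
F4 | step 12 | 4α,18-epoxide of diol 17 | C=CC[C@@]1(C)[C@H](C)C[C@H](O)[C@]2(CO)C1=CCC[C@]2(O3)C3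
F5 | step 12 | 18-chloro-4α,6α,19-triol (19 without the acetyl groups) | C=CC[C@@]1(C)[C@H](C)C[C@H](O)[C@]2(CO)C1=CCC[C@]2(O)CCl
F6 | step 15 | acetonide of side-chain diol 20 | CC3(C)OCC(C[C@@]1(C)[C@H](C)C[C@H](OC(C)=O)[C@]2(COC(C)=O)C1=CCC[C@]2(O)CCl)O3
F7 | step 15 | F6 with 1β-OH and 10β-H | CC3(C)OCC(C[C@@]1(C)[C@H](C)C[C@H](OC(C)=O)[C@]2(COC(C)=O)[C@@H]1[C@H](O)CC[C@]2(O)CCl)O3
F8 | step 15 | 1β-(S)-2-methylbutanoate of F7 | CC3(C)OCC(C[C@@]1(C)[C@H](C)C[C@H](OC(C)=O)[C@]2(COC(C)=O)[C@@H]1[C@H](OC(=O)[C@@H](C)CC)CC[C@]2(O)CCl)O3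
F9 | step 15 | C12 aldehyde carrying the 1β-(S)-2-methylbutanoate | O=CC[C@@]1(C)[C@H](C)C[C@H](OC(C)=O)[C@]2(COC(C)=O)[C@@H]1[C@H](OC(=O)[C@@H](C)CC)CC[C@]2(O)CCl
F10 | step 15 | (12S)-12-hydroxy compound carrying the 1β-(S)-2-methylbutanoate | O[C@@H](C[C@@]1(C)[C@H](C)C[C@H](OC(C)=O)[C@]2(COC(C)=O)[C@@H]1[C@H](OC(=O)[C@@H](C)CC)CC[C@]2(O)CCl)C1=CC(=O)OC1
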